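**Retrosynthetic overview**
- The target comes from global desilylation of a hexa-silyl lactone; the butyrolactone comes from reduction of an N-acyloxazolidinone next to a methyl ester, lactonisation and α-epimerisation to trans.
- Key disconnection: the central C3–C4 (8–8′) bond is made by iron-mediated oxidative heterocoupling of two lithium enolates (imide of the open-diol half, methyl ester of the dihydrobenzofuran half). One enolate is oxidised to an α-carbonyl radical/enolonium equivalent, so two normally nucleophilic α-carbons are joined; the Evans auxiliary sets C4.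
- Both halves come from one arylacetyl imide: a magnesium-catalysed anti-aldol gives the (1S,2S)-diol, and a boron syn-aldol followed by acid cyclisation gives the trans-(2S,3R)-dihydrobenzofuran. The C3 side chains are added by Heck/hydrogenation.
- The arylacetyl imide comes from 5-bromo-o-vanillin by benzylation, Corey–Fuchs olefination and copper-catalysed ynamide formation/hydration.
- Ring order: dihydrobenzofuran ring first (step 12), butyrolactone ring last (step 15).

Assumption: the configuration is taken exactly as written in the SMILES, which I read as lactone (3R,4R), dihydrobenzofuran (2S,3R) and open 1,3-diol (1S,2S).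

Abbreviations: TBS = tert-butyldimethylsilyl.
ArD = 3-[(1S,2S)-1,3-bis(TBSO)-1-(3-methoxy-4-(TBSO)phenyl)propan-2-yl]-5-methoxy-4-(TBSO)phenyl.
ArF = (2S,3R)-7-methoxy-2-[3-methoxy-4-(TBSO)phenyl]-3-[(TBSO)methyl]-2,3-dihydrobenzofuran-5-yl.

**Route**

Step 1
Reactants: 1 5-bromo-2-hydroxy-3-methoxybenzaldehyde
Product: 2 2-(benzyloxy)-5-bromo-3-methoxybenzaldehyde
Conditions: BnBr, K2CO3, DMF, 50 °C
Reagents that add atoms: benzyl bromide BrCc1ccccc1
Why: Williamson ether synthesis masks the phenol so that the later arylacetyl imide cannot lactonise to a benzofuranone; no stereocentre is involved.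

Step 2
Reactants: 2 2-(benzyloxy)-5-bromo-3-methoxybenzaldehyde
Product: 3 2-(benzyloxy)-5-bromo-1-(2,2-dibromovinyl)-3-methoxybenzene
Conditions: CBr4, PPh3, Zn dust, CH2Cl2, 0 °C → rt
Reagents that add atoms: carbon tetrabromide BrC(Br)(Br)Br
Why: Corey–Fuchs dibromo-olefination adds the one carbon needed for the arylacetyl unit; no stereocentre is involved.

Step 3
Reactants: 3 2-(benzyloxy)-5-bromo-1-(2,2-dibromovinyl)-3-methoxybenzene; 4 (S)-4-benzyloxazolidin-2-one
Product: 6 (S)-4-benzyl-3-{2-[2-(benzyloxy)-5-bromo-3-methoxyphenyl]acetyl}oxazolidin-2-one, via ynamide 5 (not isolated)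
Conditions: CuI (12 mol%), N,N′-dimethylethylenediamine (18 mol%), Cs2CO3 (4 equiv), 1,4-dioxane, 65 °C; then 1 M aq HCl, THF, rt
Reagents that add atoms: water O
Why: Copper-catalysed C–N coupling of a 1,1-dibromoalkene (ynamide synthesis) followed by acid-catalysed ynamide hydration (water adds to the N-bearing carbon of the keteniminium) gives the arylacetyl imide directly, and the vinylic dibromide couples well below the temperature at which the aryl bromide would react; the only stereocentre is that of 4.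

Step 4
Reactants: 6 (S)-4-benzyl-3-{2-[2-(benzyloxy)-5-bromo-3-methoxyphenyl]acetyl}oxazolidin-2-one; 7 4-(benzyloxy)-3-methoxybenzaldehyde
Product: 8 (S)-4-benzyl-3-[(2R,3S)-2-[2-(benzyloxy)-5-bromo-3-methoxyphenyl]-3-[4-(benzyloxy)-3-methoxyphenyl]-3-(trimethylsilyloxy)propanoyl]oxazolidin-2-one
Conditions: MgCl2 (0.2 equiv), Et3N (2 equiv), Me3SiCl (1.5 equiv), EtOAc, 23 °C
Reagents that add atoms: chlorotrimethylsilane C[Si](C)(C)Cl
Why: Evans magnesium-halide-catalysed anti-aldol (soft enolisation, magnesium-chelated Z-enolate, boat transition state, silylation as turnover step), here extended to an α-aryl acyl group, adds the non-enolisable aldehyde to the enolate face opposite the auxiliary benzyl group and so sets both centres of the open diol unit as (2R,3S), while the silyl ether blocks retro-aldol.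

Step 5
Reactants: 8 (S)-4-benzyl-3-[(2R,3S)-2-[2-(benzyloxy)-5-bromo-3-methoxyphenyl]-3-[4-(benzyloxy)-3-methoxyphenyl]-3-(trimethylsilyloxy)propanoyl]oxazolidin-2-one
Product: 9 (1S,2S)-2-[2-(benzyloxy)-5-bromo-3-methoxyphenyl]-1-[4-(benzyloxy)-3-methoxyphenyl]propane-1,3-diol
Conditions: LiBH4, H2O (1 equiv), Et2O/THF, 0 °C; then aq citric acid, MeOH, rt
Reagents that add atoms: none
Why: Reductive cleavage of the N-acyloxazolidinone with LiBH4 gives the primary alcohol and returns the auxiliary, and the acidic work-up removes the trimethylsilyl group; both stereocentres are untouched (C2 changes from R to S only through CIP priorities).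

Step 6
Reactants: 4 (S)-4-benzyloxazolidin-2-one; 10 acryloyl chloride
Product: 11 (S)-3-acryloyl-4-benzyloxazolidin-2-one
Conditions: Et3N, LiCl, THF, −20 °C → rt
Reagents that add atoms: none
Why: Lithium-chloride-assisted N-acylation of the oxazolidinone under amine base avoids strongly basic conditions that polymerise the acrylate; no new stereocentre.

Step 7
Reactants: 9 (1S,2S)-2-[2-(benzyloxy)-5-bromo-3-methoxyphenyl]-1-[4-(benzyloxy)-3-methoxyphenyl]propane-1,3-diol; 11 (S)-3-acryloyl-4-benzyloxazolidin-2-one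
Product: 13 (S)-4-benzyl-3-[3-{3-[(1S,2S)-1,3-dihydroxy-1-(4-hydroxy-3-methoxyphenyl)propan-2-yl]-4-hydroxy-5-methoxyphenyl}propanoyl]oxazolidin-2-one, via Heck enoyl imide 12 (not isolated)
Conditions: Pd(OAc)2 (5 mol%), P(t-Bu)3·HBF4 (10 mol%), Cy2NMe, 1,4-dioxane, 50 °C; then filter, 10% Pd/C, H2 (1 atm), EtOAc/EtOH, rt
Reagents that add atoms: none
Why: Mizoroki–Heck coupling of the electron-rich aryl bromide with the acryloyl imide, followed in the same pot by catalytic hydrogenation (alkene saturation and hydrogenolysis of both aryl benzyl ethers), installs the auxiliary-bearing C3 side chain; the residual amine keeps the medium non-acidic so the p-hydroxybenzyl alcohol does not ionise, and no stereocentre is touched.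

Step 8
Reactants: 13 (S)-4-benzyl-3-[3-{3-[(1S,2S)-1,3-dihydroxy-1-(4-hydroxy-3-methoxyphenyl)propan-2-yl]-4-hydroxy-5-methoxyphenyl}propanoyl]oxazolidin-2-one
Product: 14 (S)-4-benzyl-3-[3-(ArD)propanoyl]oxazolidin-2-one (fragment 1; all four hydroxyls as TBS ethers)
Conditions: TBSOTf (6 equiv), 2,6-lutidine (8 equiv), CH2Cl2, −78 → 0 °C
Reagents that add atoms: tert-butyldimethylsilyl trifluoromethanesulfonate CC(C)(C)[Si](C)(C)OS(=O)(=O)C(F)(F)F
Why: Exhaustive O-silylation of two phenols, the primary and the hindered benzylic alcohol removes every acidic proton before the enolate chemistry; stereocentres are unaffected.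

Step 9
Reactants: 6 (S)-4-benzyl-3-{2-[2-(benzyloxy)-5-bromo-3-methoxyphenyl]acetyl}oxazolidin-2-one; 7 4-(benzyloxy)-3-methoxybenzaldehyde
Product: 15 (S)-4-benzyl-3-[(2S,3S)-2-[2-(benzyloxy)-5-bromo-3-methoxyphenyl]-3-[4-(benzyloxy)-3-methoxyphenyl]-3-hydroxypropanoyl]oxazolidin-2-one
Conditions: Bu2BOTf, i-Pr2NEt, CH2Cl2, −78 → 0 °C; 7, −78 → 0 °C; then pH 7 buffer, MeOH, 30% H2O2, 0 °C
Reagents that add atoms: none
Why: Evans syn-aldol through the dibutylboron Z-enolate and a closed Zimmerman–Traxler transition state with the dipole-minimised auxiliary attacks the enolate face opposite to that used in step 4, so the same imide gives the (2S) centre that becomes C3 (R) of the dihydrobenzofuran; the carbinol centre is erased in step 12.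

Step 10
Reactants: 15 (S)-4-benzyl-3-[(2S,3S)-2-[2-(benzyloxy)-5-bromo-3-methoxyphenyl]-3-[4-(benzyloxy)-3-methoxyphenyl]-3-hydroxypropanoyl]oxazolidin-2-one
Product: 16 (1S,2R)-2-[2-(benzyloxy)-5-bromo-3-methoxyphenyl]-1-[4-(benzyloxy)-3-methoxyphenyl]propane-1,3-diol
Conditions: LiBH4, MeOH (1 equiv), THF, 0 °C
Reagents that add atoms: none
Why: Reductive removal of the auxiliary with LiBH4 gives the 1,3-diol without touching either stereocentre (C2 changes from S to R only through CIP priorities).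

Step 11
Reactants: 16 (1S,2R)-2-[2-(benzyloxy)-5-bromo-3-methoxyphenyl]-1-[4-(benzyloxy)-3-methoxyphenyl]propane-1,3-diol; 17 methyl acrylate
Product: 19 methyl 3-{3-[(1S,2R)-1,3-dihydroxy-1-(4-hydroxy-3-methoxyphenyl)propan-2-yl]-4-hydroxy-5-methoxyphenyl}propanoate, via Heck cinnamate 18 (not isolated)
Conditions: Pd(OAc)2 (5 mol%), P(t-Bu)3·HBF4 (10 mol%), Cy2NMe, 1,4-dioxane, 50 °C; then filter, 10% Pd/C, H2 (1 atm), EtOAc/EtOH, rt
Reagents that add atoms: none
Why: The same Mizoroki–Heck/hydrogenation–hydrogenolysis sequence as in step 7 installs the ester side chain and frees both phenols for the cyclisation; no stereocentre is touched.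

Step 12
Reactants: 19 methyl 3-{3-[(1S,2R)-1,3-dihydroxy-1-(4-hydroxy-3-methoxyphenyl)propan-2-yl]-4-hydroxy-5-methoxyphenyl}propanoate
Product: 20 methyl 3-[(2S,3R)-2-(4-hydroxy-3-methoxyphenyl)-3-(hydroxymethyl)-7-methoxy-2,3-dihydrobenzofuran-5-yl]propanoate
Conditions: p-TsOH·H2O (5 mol%), CH2Cl2/THF, 0 °C → rt
Reagents that add atoms: none
Why: Acid-catalysed dehydrative cyclisation through the p-quinone methide (benzylic cation), captured 5-exo by the ortho phenol anti to the C3 hydroxymethyl group, gives the trans ring under kinetic and thermodynamic control, so C2 (S) follows from the fixed C3 (R) whatever the carbinol configuration was.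

Step 13
Reactants: 20 methyl 3-[(2S,3R)-2-(4-hydroxy-3-methoxyphenyl)-3-(hydroxymethyl)-7-methoxy-2,3-dihydrobenzofuran-5-yl]propanoate
Product: 21 methyl 3-(ArF)propanoate (fragment 2; phenol and primary alcohol as TBS ethers)
Conditions: TBSCl (2.5 equiv), imidazole, DMF, rt
Reagents that add atoms: tert-butyldimethylsilyl chloride CC(C)(C)[Si](C)(C)Cl
Why: Standard silylation of the phenol and primary alcohol removes the acidic protons before enolate formation; stereocentres are unaffected.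

Step 14
Reactants: 14 (S)-4-benzyl-3-[3-(ArD)propanoyl]oxazolidin-2-one; 21 methyl 3-(ArF)propanoate
Product: 22 methyl (2RS,3R)-3-(ArD-methyl)-2-(ArF-methyl)-4-[(S)-4-benzyl-2-oxooxazolidin-3-yl]-4-oxobutanoate (epimers at C2)
Conditions: 14 (1 equiv), 21 (1.2 equiv), LiN(i-Pr)2 (2.3 equiv), THF, −78 °C, 30 min; Fe(acac)3 [Fe(C5H7O2)3] (2.2 equiv), −78 °C → rt
Reagents that add atoms: none
Why: Oxidative enolate heterocoupling, in which trivalent iron oxidises the mixed lithium enolate aggregate by one electron so that one α-carbon reacts as an α-carbonyl radical/enolonium equivalent with the other enolate, forms the central bond on the face of the chelated imide Z-enolate opposite the auxiliary benzyl group and fixes the (R) centre that becomes lactone C4, while the ester α-centre forms as a mixture that step 15 corrects.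

Step 15
Reactants: 22 methyl (2RS,3R)-3-(ArD-methyl)-2-(ArF-methyl)-4-[(S)-4-benzyl-2-oxooxazolidin-3-yl]-4-oxobutanoate
Product: 24 (3R,4R)-4-(ArD-methyl)-3-(ArF-methyl)dihydrofuran-2(3H)-one, via hydroxy ester 23 (not isolated)
Conditions: LiBH4 (1.2 equiv), MeOH (1.2 equiv), THF, 0 °C; aq NH4Cl; crude in PhMe, DBU (1 equiv), 60 °C
Reagents that add atoms: none
Why: Chemoselective reduction of the imide in the presence of the α-branched methyl ester, 5-exo lactonisation of the resulting γ-hydroxy ester and DBU-mediated epimerisation of the lactone α-centre converge both C2 epimers on the thermodynamically favoured trans-3,4-dibenzyl lactone, which with C4 fixed as R means C3 is R.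

Step 16
Reactants: 24 (3R,4R)-4-(ArD-methyl)-3-(ArF-methyl)dihydrofuran-2(3H)-one
Product: 25 (3R,4R)-4-{3-[(1S,2S)-1,3-dihydroxy-1-(4-hydroxy-3-methoxyphenyl)propan-2-yl]-4-hydroxy-5-methoxybenzyl}-3-{[(2S,3R)-2-(4-hydroxy-3-methoxyphenyl)-3-(hydroxymethyl)-7-methoxy-2,3-dihydrobenzofuran-5-yl]methyl}dihydrofuran-2(3H)-one
Conditions: Bu4NF (8 equiv), AcOH (8 equiv), THF, 0 °C → rt
Reagents that add atoms: none
Why: Fluoride-mediated cleavage of all six silyl ethers, buffered with acetic acid so the liberated p-hydroxybenzyl alcohol neither forms a quinone methide nor closes onto the neighbouring phenol, releases the target without touching any stereocentre.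

**Compound list**

1 | 5-bromo-2-hydroxy-3-methoxybenzaldehyde | COc1cc(Br)cc(C=O)c1O | starting material
2 | 2-(benzyloxy)-5-bromo-3-methoxybenzaldehyde | COc1cc(Br)cc(C=O)c1OCc1ccccc1 | intermediate
3 | 2-(benzyloxy)-5-bromo-1-(2,2-dibromovinyl)-3-methoxybenzene | COc1cc(Br)cc(C=C(Br)Br)c1OCc1ccccc1 | intermediate
4 | (S)-4-benzyloxazolidin-2-one | O=C1N[C@@H](Cc2ccccc2)CO1 | starting material
5 | (S)-4-benzyl-3-{[2-(benzyloxy)-5-bromo-3-methoxyphenyl]ethynyl}oxazolidin-2-one (ynamide) | COc1cc(Br)cc(C#CN2[C@@H](Cc3ccccc3)COC2=O)c1OCc1ccccc1 | intermediate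
6 | (S)-4-benzyl-3-{2-[2-(benzyloxy)-5-bromo-3-methoxyphenyl]acetyl}oxazolidin-2-one | COc1cc(Br)cc(CC(=O)N2[C@@H](Cc3ccccc3)COC2=O)c1OCc1ccccc1 | intermediate
7 | 4-(benzyloxy)-3-methoxybenzaldehyde | COc1cc(C=O)ccc1OCc1ccccc1 | starting material
8 | (S)-4-benzyl-3-[(2R,3S)-2-[2-(benzyloxy)-5-bromo-3-methoxyphenyl]-3-[4-(benzyloxy)-3-methoxyphenyl]-3-(trimethylsilyloxy)propanoyl]oxazolidin-2-one | O=C(N1[C@@H](Cc2ccccc2)COC1=O)[C@H](c1cc(Br)cc(OC)c1OCc1ccccc1)[C@H](O[Si](C)(C)C)c1ccc(OCc2ccccc2)c(OC)c1 | intermediate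
9 | (1S,2S)-2-[2-(benzyloxy)-5-bromo-3-methoxyphenyl]-1-[4-(benzyloxy)-3-methoxyphenyl]propane-1,3-diol | COc1cc([C@@H](O)[C@H](CO)c2cc(Br)cc(OC)c2OCc2ccccc2)ccc1OCc1ccccc1 | intermediate
10 | acryloyl chloride | C=CC(=O)Cl | starting material
11 | (S)-3-acryloyl-4-benzyloxazolidin-2-one | C=CC(=O)N1[C@@H](Cc2ccccc2)COC1=O | intermediate
12 | (S)-4-benzyl-3-[(E)-3-{4-(benzyloxy)-3-[(1S,2S)-1-(4-(benzyloxy)-3-methoxyphenyl)-1,3-dihydroxypropan-2-yl]-5-methoxyphenyl}acryloyl]oxazolidin-2-one | COc1cc([C@@H](O)[C@H](CO)c2cc(/C=C/C(=O)N3[C@@H](Cc4ccccc4)COC3=O)cc(OC)c2OCc2ccccc2)ccc1OCc1ccccc1 | intermediate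
13 | (S)-4-benzyl-3-[3-{3-[(1S,2S)-1,3-dihydroxy-1-(4-hydroxy-3-methoxyphenyl)propan-2-yl]-4-hydroxy-5-methoxyphenyl}propanoyl]oxazolidin-2-one | COc1cc([C@@H](O)[C@H](CO)c2cc(CCC(=O)N3[C@@H](Cc4ccccc4)COC3=O)cc(OC)c2O)ccc1O | intermediate
14 | (S)-4-benzyl-3-[3-(ArD)propanoyl]oxazolidin-2-one (fragment 1) | COc1cc([C@@H](O[Si](C)(C)C(C)(C)C)[C@H](CO[Si](C)(C)C(C)(C)C)c2cc(CCC(=O)N3[C@@H](Cc4ccccc4)COC3=O)cc(OC)c2O[Si](C)(C)C(C)(C)C)ccc1O[Si](C)(C)C(C)(C)C | intermediate
15 | (S)-4-benzyl-3-[(2S,3S)-2-[2-(benzyloxy)-5-bromo-3-methoxyphenyl]-3-[4-(benzyloxy)-3-methoxyphenyl]-3-hydroxypropanoyl]oxazolidin-2-one | O=C(N1[C@@H](Cc2ccccc2)COC1=O)[C@@H](c1cc(Br)cc(OC)c1OCc1ccccc1)[C@H](O)c1ccc(OCc2ccccc2)c(OC)c1 | intermediate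
16 | (1S,2R)-2-[2-(benzyloxy)-5-bromo-3-methoxyphenyl]-1-[4-(benzyloxy)-3-methoxyphenyl]propane-1,3-diol | COc1cc([C@@H](O)[C@@H](CO)c2cc(Br)cc(OC)c2OCc2ccccc2)ccc1OCc1ccccc1 | intermediate
17 | methyl acrylate | C=CC(=O)OC | starting material
18 | methyl (E)-3-{4-(benzyloxy)-3-[(1S,2R)-1-(4-(benzyloxy)-3-methoxyphenyl)-1,3-dihydroxypropan-2-yl]-5-methoxyphenyl}acrylate | COc1cc([C@@H](O)[C@@H](CO)c2cc(/C=C/C(=O)OC)cc(OC)c2OCc2ccccc2)ccc1OCc1ccccc1 | intermediate
19 | methyl 3-{3-[(1S,2R)-1,3-dihydroxy-1-(4-hydroxy-3-methoxyphenyl)propan-2-yl]-4-hydroxy-5-methoxyphenyl}propanoate | COc1cc([C@@H](O)[C@@H](CO)c2cc(CCC(=O)OC)cc(OC)c2O)ccc1O | intermediate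
20 | methyl 3-[(2S,3R)-2-(4-hydroxy-3-methoxyphenyl)-3-(hydroxymethyl)-7-methoxy-2,3-dihydrobenzofuran-5-yl]propanoate | COC(=O)CCc1cc(OC)c2c(c1)[C@H](CO)[C@@H](c1ccc(O)c(OC)c1)O2 | intermediate
21 | methyl 3-(ArF)propanoate (fragment 2) | COC(=O)CCc1cc(OC)c2c(c1)[C@H](CO[Si](C)(C)C(C)(C)C)[C@@H](c1ccc(O[Si](C)(C)C(C)(C)C)c(OC)c1)O2 | intermediate
22 | methyl (2RS,3R)-3-(ArD-methyl)-2-(ArF-methyl)-4-[(S)-4-benzyl-2-oxooxazolidin-3-yl]-4-oxobutanoate (C2 left undefined, epimer mixture) | COc1cc([C@@H](O[Si](C)(C)C(C)(C)C)[C@H](CO[Si](C)(C)C(C)(C)C)c2cc(C[C@@H](C(=O)N3[C@@H](Cc4ccccc4)COC3=O)C(Cc3cc(OC)c4c(c3)[C@H](CO[Si](C)(C)C(C)(C)C)[C@@H](c3ccc(O[Si](C)(C)C(C)(C)C)c(OC)c3)O4)C(=O)OC)cc(OC)c2O[Si](C)(C)C(C)(C)C)ccc1O[Si](C)(C)C(C)(C)C | intermediate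
23 | methyl (2RS,3R)-3-(ArD-methyl)-2-(ArF-methyl)-4-hydroxybutanoate | COc1cc([C@@H](O[Si](C)(C)C(C)(C)C)[C@H](CO[Si](C)(C)C(C)(C)C)c2cc(C[C@@H](CO)C(Cc3cc(OC)c4c(c3)[C@H](CO[Si](C)(C)C(C)(C)C)[C@@H](c3ccc(O[Si](C)(C)C(C)(C)C)c(OC)c3)O4)C(=O)OC)cc(OC)c2O[Si](C)(C)C(C)(C)C)ccc1O[Si](C)(C)C(C)(C)C | intermediate
24 | (3R,4R)-4-(ArD-methyl)-3-(ArF-methyl)dihydrofuran-2(3H)-one | COc1cc([C@@H](O[Si](C)(C)C(C)(C)C)[C@H](CO[Si](C)(C)C(C)(C)C)c2cc(C[C@H]3COC(=O)[C@@H]3Cc3cc(OC)c4c(c3)[C@H](CO[Si](C)(C)C(C)(C)C)[C@@H](c3ccc(O[Si](C)(C)C(C)(C)C)c(OC)c3)O4)cc(OC)c2O[Si](C)(C)C(C)(C)C)ccc1O[Si](C)(C)C(C)(C)C | intermediate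
25 | CNP0199264.2 | COc1cc([C@@H](O)[C@H](CO)c2cc(C[C@H]3COC(=O)[C@@H]3Cc3cc(OC)c4c(c3)[C@H](CO)[C@@H](c3ccc(O)c(OC)c3)O4)cc(OC)c2O)ccc1O | target

**Totals**

Total step count: 16. Longest linear sequence: 11 steps (1, 2, 3, 9, 10, 11, 12, 13, 14, 15, 16).

**Three steps most likely to fail**

Step 14 (oxidative heterocoupling of two large, hexa-silylated fragments; homodimerisation and low conversion are the main dangers). The fallback sets out from 14 and 21 and comes back at 22. Instead of oxidising a mixed enolate aggregate, the imide is pre-oxidised: 14 is converted through its dibutylboron enolate (Bu2BOTf, i-Pr2NEt) and N-bromosuccinimide into (S)-4-benzyl-3-[2-bromo-3-(ArD)propanoyl]oxazolidin-2-one F1. Ester 21 is converted with LiN(i-Pr)2 and Me3SiCl into its ketene acetal, 1-methoxy-1-(trimethylsilyloxy)-3-(ArF)prop-1-ene F2. Et3B/air-initiated radical addition of the electrophilic α-imide radical from F1 to the electron-rich alkene of F2, in the presence of MgBr2·OEt2 to keep the auxiliary chelated and face-selective, followed by loss of Me3SiBr, gives 22, and the route continues with step 15.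

Step 4 (the magnesium-catalysed anti-aldol is established for alkyl acyl groups; the hindered α-aryl imide may give low anti selectivity or retro-aldol). The fallback sets out from 6 and comes back at 9, and sets the benzylic centre under thermodynamic instead of kinetic control. The dibutylboron enolate of 6 is added to aldehyde 7 precomplexed with TiCl4 (open transition state, non-Evans syn) to give (S)-4-benzyl-3-[(2R,3R)-2-[2-(benzyloxy)-5-bromo-3-methoxyphenyl]-3-[4-(benzyloxy)-3-methoxyphenyl]-3-hydroxypropanoyl]oxazolidin-2-one F3, which already has the correct C2. LiBH4 reduction gives (1R,2S)-2-[2-(benzyloxy)-5-bromo-3-methoxyphenyl]-1-[4-(benzyloxy)-3-methoxyphenyl]propane-1,3-diol F4. Treatment with 2,2-dimethoxypropane and catalytic BF3·OEt2 in CH2Cl2 closes the acetonide and equilibrates the p-alkoxybenzylic carbon through its cation to the diequatorial (4S,5S)-4-[4-(benzyloxy)-3-methoxyphenyl]-5-[2-(benzyloxy)-5-bromo-3-methoxyphenyl]-2,2-dimethyl-1,3-dioxane F5. Hydrolysis in aqueous acetic acid gives 9.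

Step 3 (the aryl bromide may compete in the copper coupling, and the keteniminium formed on hydration could be trapped by the ortho benzyloxy oxygen to give a 2-amidobenzofuran). The fallback sets out from 2 and comes back at 6 by a classical homologation, one step longer. Van Leusen reductive cyanation of 2 (TosMIC, KOt-Bu, DME, −30 °C, then MeOH, reflux) gives 2-[2-(benzyloxy)-5-bromo-3-methoxyphenyl]acetonitrile F6. Hydrolysis with KOH in aqueous ethanol gives 2-[2-(benzyloxy)-5-bromo-3-methoxyphenyl]acetic acid F7. The mixed pivalic anhydride of F7 (pivaloyl chloride, Et3N) is then treated with 4 and LiCl to give 6.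

Further compounds
F1 | step 14 | (S)-4-benzyl-3-[2-bromo-3-(ArD)propanoyl]oxazolidin-2-one (C–Br centre undefined) | COc1cc([C@@H](O[Si](C)(C)C(C)(C)C)[C@H](CO[Si](C)(C)C(C)(C)C)c2cc(CC(Br)C(=O)N3[C@@H](Cc4ccccc4)COC3=O)cc(OC)c2O[Si](C)(C)C(C)(C)C)ccc1O[Si](C)(C)C(C)(C)C
F2 | step 14 | 1-methoxy-1-(trimethylsilyloxy)-3-(ArF)prop-1-ene (alkene geometry undefined) | COC(O[Si](C)(C)C)=CCc1cc(OC)c2c(c1)[C@H](CO[Si](C)(C)C(C)(C)C)[C@@H](c1ccc(O[Si](C)(C)C(C)(C)C)c(OC)c1)O2
F3 | step 4 | (S)-4-benzyl-3-[(2R,3R)-2-[2-(benzyloxy)-5-bromo-3-methoxyphenyl]-3-[4-(benzyloxy)-3-methoxyphenyl]-3-hydroxypropanoyl]oxazolidin-2-one | O=C(N1[C@@H](Cc2ccccc2)COC1=O)[C@H](c1cc(Br)cc(OC)c1OCc1ccccc1)[C@@H](O)c1ccc(OCc2ccccc2)c(OC)c1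
F4 | step 4 | (1R,2S)-2-[2-(benzyloxy)-5-bromo-3-methoxyphenyl]-1-[4-(benzyloxy)-3-methoxyphenyl]propane-1,3-diol | COc1cc([C@H](O)[C@H](CO)c2cc(Br)cc(OC)c2OCc2ccccc2)ccc1OCc1ccccc1
F5 | step 4 | (4S,5S)-4-[4-(benzyloxy)-3-methoxyphenyl]-5-[2-(benzyloxy)-5-bromo-3-methoxyphenyl]-2,2-dimethyl-1,3-dioxane | COc1cc([C@H]2OC(C)(C)OC[C@@H]2c2cc(Br)cc(OC)c2OCc2ccccc2)ccc1OCc1ccccc1
F6 | step 3 | 2-[2-(benzyloxy)-5-bromo-3-methoxyphenyl]acetonitrile | COc1cc(Br)cc(CC#N)c1OCc1ccccc1
F7 | step 3 | 2-[2-(benzyloxy)-5-bromo-3-methoxyphenyl]acetic acid | COc1cc(Br)cc(CC(=O)O)c1OCc1ccccc1
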